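We must choose a temperature programme for this batch now, and one rate tells us how long warmth can be afforded.

    intermediate ⇌ target (K1 = 2.6, k1 = 0.12 s⁻¹, Ea1 = 75.0 kJ mol⁻¹, ΔH1 = −76.0 kJ mol⁻¹)
    intermediate ⇌ isomer of the product A (K2 = 2.5, k2 = 0.067 s⁻¹, Ea2 = 64.0 kJ mol⁻¹, ΔH2 = −2.00 kJ mol⁻¹)
    intermediate → decomposed reagent (k3 = 0.10 s⁻¹, Ea3 = 78.0 kJ mol⁻¹)
    starting material + protic impurity → quenched substrate (k4 = 2000 M⁻¹ s⁻¹, Ea4 = 36.0 kJ mol⁻¹)
    starting material → intermediate (k5 = 1.3 s⁻¹, Ea5 = 62.0 kJ mol⁻¹)
    target ⇌ isomer of the product B (K6 = 0.39, k6 = 0.13 s⁻¹, Ea6 = 78.0 kJ mol⁻¹, ΔH6 = −6.00 kJ mol⁻¹)
    (constants at 0 °C)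

| flask | starting material | protic impurity | temperature | time | remark |
|---|---|---|---|---|---|
| noon | 1.0 mM | 0.0500 mM | −20 °C | 40 s |  |
| autumn | 1.0 mM | 0.0500 mM | 0 °C | 40 s |  |
| dusk | 1.0 mM | 0.0500 mM | −40 °C | 40 s |  |
| spring | 1.0 mM | 0.0500 mM |  | 40 s | at 0 °C until 20 s, from then on at −40 °C |

* the flask that comes out highest in amount of target, in percent of the starting material charged, or "all alike" when all lie within 1.5 percentage points (noon / autumn / dusk / spring / all alike)
* target at the end, in percent of the starting material charged, noon
* target at the end, in percent of the starting material charged, autumn
* target at the end, in percent of the starting material charged, dusk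
* target at the end, in percent of the starting material charged, spring

- all constants are for 0 °C and move with temperature by the activation energies and enthalpies

**The bleed.** At 0 °C the starting material becomes intermediate with a half-life of 0.533 s. The exchange of intermediate with isomer of the product A relaxes with a half-life of 7.39 s, shorter than the warm stage of 20 s. For a reckoning we treat intermediate, target and both isomers as one pool at their equilibrium ratios (a pre-equilibrium), with the intermediate feeding decomposed reagent. Those ratios give intermediate 14.1% of the pool and target 36.5%. This overstates the intermediate's share, because its decomposition constant 0.10 s⁻¹ is of like size to its exchange constant with target 0.12 s⁻¹. The decomposition constant times that share gives the pool a decay constant of 0.0141 s⁻¹, and so a half-life against decomposition of 49.3 s. This bleed half-life is far longer than the 0.533 s of the making.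

**Cold stage.** From the hottest flask to the coldest, decomposition slows by a factor of 360. In dusk's cold, target and isomer of the product B relax with a half-life of 12.2 min, longer than the 40 s of the run. So we expect spring to keep at the end roughly what it holds at the change.

**The bracket.** Suppose nothing is lost on the way in. The bleed then leaves 75.5% of the pool after the warm stage, and target's share of it gives an estimated ceiling of 27.6%. For a floor we also charge two losses at their initial rates. The charge passes the impurity at 92.9%, and 65.2% of the intermediate escapes decomposition on its first passage. That gives 16.7%. The floor counts some decomposition twice, so we commit to the middle, 22.1%, and the hand stops there.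

**The forecast.** It names spring, because the warm stage “builds the target near its peak”. It gives 23.5% for spring, 18.7% for autumn, 17.5% for noon and 0.33% for dusk. Its spring value lies under our ceiling, over our floor, and a little above our middle.

**The flask.** Spring comes out highest at 21.8%, against 17.4% for autumn, 17.1% for noon and 0.324% for dusk. Its target read 21.8% at the change, 20.0 s, and 21.8% at 40.0 s. Autumn read the same 21.8% at 20.0 s and stayed warm. By the bleed half-life, 75.5% of that should survive the further 20.0 s, which gives 16.5%, and autumn reads 17.4%.

The numbers of this flask are assumed; what happens was integrated by code.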